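**Plan**

1. Retrosynthesis: the C4–C5 bond of 1-(4-hydroxyphenyl)octadecan-5-one (ketone carbon C5 to the methylene C4 on the arylbutyl side) is cut first, as a decarboxylative Claisen condensation; C3–C4 is cut second, as a malonate alkylation.
2. Remark on the chemistry: the ketone is assumed to arise in nature as in the gingerol/curcuminoid family, where a condensing enzyme joins a fatty acyl thioester to a carboxyl-activated methylene with loss of CO2; the key step copies this event.
3. The feature that allows it is the C5 carbonyl with its enolisable C4 methylene, which can carry carboxyl groups as temporary activators; the only ring, the para-hydroxyphenyl ring, lies four carbons away, is bought, and is only masked as a benzyl ether.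
4. Forward: 3-(4-hydroxyphenyl)propanol → O-benzyl ether → bromide → dibenzyl alkylmalonate (C3–C4) → half ester → magnesium-mediated decarboxylative acylation with tetradecanoyl chloride (C4–C5) → one-pot hydrogenolysis and decarboxylation.
5. Helpers: two carboxyl groups on C4 (one leaves as CO2 in the key step, the other in the last step) and the benzyl group on the phenol; all are removed in the last step.
6. Stereochemistry: the target is achiral; the C4 stereocentre of the intermediates is racemic and is erased in the last step.

Key step: step 5

**Route**

Step 1
Reactants: 1 3-(4-hydroxyphenyl)propan-1-ol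
Product: 2 3-[4-(benzyloxy)phenyl]propan-1-ol
Conditions: BnBr (1.05 equiv), K2CO3, acetone, reflux
Reagents that add atoms: benzyl bromide, BrCc1ccccc1
Why: Williamson ether synthesis, in which carbonate deprotonates only the phenol (far more acidic than the aliphatic alcohol), so the phenoxide alone should be benzylated.

Step 2
Reactants: 2 3-[4-(benzyloxy)phenyl]propan-1-ol
Product: 3 1-(benzyloxy)-4-(3-bromopropyl)benzene
Conditions: CBr4, PPh3, CH2Cl2, 0 °C to rt
Reagents that add atoms: carbon tetrabromide, BrC(Br)(Br)Br
Why: Appel reaction, in which the primary alcohol is activated as an alkoxyphosphonium ion and displaced by bromide (SN2) under neutral conditions that leave the aryl benzyl ether untouched.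

Step 3
Reactants: 3 1-(benzyloxy)-4-(3-bromopropyl)benzene; 4 dibenzyl malonate
Product: 5 dibenzyl 2-{3-[4-(benzyloxy)phenyl]propyl}malonate
Conditions: 4 (2 equiv), NaH (1.5 equiv), THF–DMF, 0 °C; then 3, NaI (cat.), 60 °C
Reagents that add atoms: none
Why: Malonic ester alkylation, in which the sodium enolate of 4 (used in excess to hold back dialkylation) displaces the unhindered primary bromide by SN2 and so installs C4 of the target with two carboxyl groups as activating helpers.

Step 4
Reactants: 5 dibenzyl 2-{3-[4-(benzyloxy)phenyl]propyl}malonate
Product: 6 2-[(benzyloxy)carbonyl]-5-[4-(benzyloxy)phenyl]pentanoic acid (the monobenzyl half ester of the alkylmalonic acid, racemic)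
Conditions: KOH (1.05 equiv), THF–H2O, 0 °C; then 1 M HCl to pH 2
Reagents that add atoms: potassium hydroxide (aqueous), [K+].[OH-]
Why: Selective monosaponification of a symmetrical malonic diester, which should stop at the half ester because the carboxylate formed first repels hydroxide and deactivates the second ester (the new stereocentre is racemic and of no consequence).

Step 5
Reactants: 6 2-[(benzyloxy)carbonyl]-5-[4-(benzyloxy)phenyl]pentanoic acid; 7 tetradecanoyl chloride
Product: 9 benzyl 2-{3-[4-(benzyloxy)phenyl]propyl}-3-oxohexadecanoate (racemic), via acylmalonic half ester 8 (not isolated)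
Conditions: MgCl2 (1.5 equiv), Et3N (3 equiv), MeCN–THF, 0 °C to rt; then 7 (1.2 equiv), 0 °C to rt; then 1 M HCl, rt to 40 °C
Reagents that add atoms: none
Why: Mg2+ binds the carboxylate and the ester carbonyl of 6 in a six-membered chelate, which makes the α-hydrogen acidic enough for Et3N, and the magnesium enolate attacks the acid chloride 7 at carbon to give the acylmalonate 8, whose free acid loses CO2 on acidic work-up through the cyclic six-membered transition state of a β-keto acid to give 9. The closest known reaction type is the magnesium-mediated decarboxylative Claisen condensation of malonic half esters with acid chlorides or acyl imidazolides (the standard β-keto ester synthesis), which is the laboratory counterpart of the enzymatic decarboxylative Claisen condensation. No ring is closed. The new stereocentre at C2 of 9 arises by unselective protonation of the enol, is racemic, and needs no control because step 6 turns this carbon into a methylene. The step needs C-acylation in preference to O-acylation at the enolate oxygen or the carboxylate, which the magnesium chelate should secure by tying up both oxygens. It also needs single acylation, which is secured because 8 is quaternary and has no α-hydrogen left to quench a second enolate; the aryl benzyl ether and the benzyl ester are inert under these conditions.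

Step 6
Reactants: 9 benzyl 2-{3-[4-(benzyloxy)phenyl]propyl}-3-oxohexadecanoate
Product: 11 1-(4-hydroxyphenyl)octadecan-5-one, via beta-keto acid 10 (not isolated)
Conditions: H2 (1 atm), 10% Pd/C, EtOAc–EtOH, rt; filter; then toluene, 80 °C
Reagents that add atoms: none
Why: Hydrogenolysis over Pd/C should cleave the benzyl ester and the benzyl aryl ether together, and the freed β-keto acid 10 loses CO2 on warming through a cyclic six-membered transition state, while the isolated aliphatic ketone and the phenol ring are not reduced at 1 atm and room temperature.

**Compound list**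

1 | 3-(4-hydroxyphenyl)propan-1-ol | OCCCc1ccc(O)cc1 | starting material
2 | 3-[4-(benzyloxy)phenyl]propan-1-ol | OCCCc1ccc(OCc2ccccc2)cc1 | intermediate
3 | 1-(benzyloxy)-4-(3-bromopropyl)benzene | BrCCCc1ccc(OCc2ccccc2)cc1 | intermediate
4 | dibenzyl malonate | O=C(CC(=O)OCc1ccccc1)OCc1ccccc1 | starting material
5 | dibenzyl 2-{3-[4-(benzyloxy)phenyl]propyl}malonate | O=C(OCc1ccccc1)C(CCCc1ccc(OCc2ccccc2)cc1)C(=O)OCc1ccccc1 | intermediate
6 | 2-[(benzyloxy)carbonyl]-5-[4-(benzyloxy)phenyl]pentanoic acid (racemic) | OC(=O)C(CCCc1ccc(OCc2ccccc2)cc1)C(=O)OCc1ccccc1 | intermediate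
7 | tetradecanoyl chloride (myristoyl chloride) | CCCCCCCCCCCCCC(=O)Cl | starting material
8 | 2-[(benzyloxy)carbonyl]-2-{3-[4-(benzyloxy)phenyl]propyl}-3-oxohexadecanoic acid (racemic; present in the flask as its magnesium chelate) | CCCCCCCCCCCCCC(=O)C(CCCc1ccc(OCc2ccccc2)cc1)(C(=O)O)C(=O)OCc1ccccc1 | intermediate (not isolated)
9 | benzyl 2-{3-[4-(benzyloxy)phenyl]propyl}-3-oxohexadecanoate (racemic) | CCCCCCCCCCCCCC(=O)C(CCCc1ccc(OCc2ccccc2)cc1)C(=O)OCc1ccccc1 | intermediate
10 | 2-[3-(4-hydroxyphenyl)propyl]-3-oxohexadecanoic acid (racemic) | CCCCCCCCCCCCCC(=O)C(CCCc1ccc(O)cc1)C(=O)O | intermediate (not isolated)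
11 | 1-(4-hydroxyphenyl)octadecan-5-one | CCCCCCCCCCCCCC(=O)CCCCc1ccc(O)cc1 | target

**Summary**

Total step count: 6. Longest linear sequence: 6 steps (1 to 11); compounds 4 and 7 enter as bought fragments.

Steps most likely to fail:

Step 5. The hindered α-alkyl magnesium enolate may acylate slowly, so that the acid chloride is lost to ketene formation with Et3N or to O-acylation at the carboxylate. The fallback builds the same β-keto ester by alkylating instead of acylating the hindered carbon. It sets out from 7, which is used to C-acylate Meldrum's acid (pyridine, CH2Cl2, 0 °C) to give 5-(1-hydroxytetradecylidene)-2,2-dimethyl-1,3-dioxane-4,6-dione F1. Heating with benzyl alcohol in toluene should give benzyl 3-oxohexadecanoate F2. C-alkylation of F2 with bromide 3 (K2CO3, NaI cat., acetone, reflux) comes back to the route at 9.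

Step 4. The saponification may run on to the malonic diacid or stop short, leaving a mixture of diester, half ester and diacid that is hard to separate. The fallback does without the half ester. It sets out from 5, which is deprotonated with NaH in toluene–THF and C-acylated with 7 to give dibenzyl 2-{3-[4-(benzyloxy)phenyl]propyl}-2-tetradecanoylpropanedioate F3. Hydrogenolysis (H2, Pd/C, EtOAc) should give 2-[3-(4-hydroxyphenyl)propyl]-2-tetradecanoylpropanedioic acid F4, which decarboxylates on warming and comes back to the route at 10, and from there goes on to 11 as in step 6.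

Step 3. The product may be alkylated a second time, or the bromide may react slowly and be lost to elimination. The fallback replaces the SN2 alkylation by a reductive alkylation that can only add one chain. It sets out from 2, which is oxidised (Dess–Martin periodinane, CH2Cl2) to 3-[4-(benzyloxy)phenyl]propanal F5. A one-pot Knoevenagel condensation and transfer hydrogenation with Meldrum's acid and Hantzsch ester (L-proline cat., EtOH, rt) should give 5-{3-[4-(benzyloxy)phenyl]propyl}-2,2-dimethyl-1,3-dioxane-4,6-dione F6. Ring opening of F6 with benzyl alcohol (toluene, 90 °C) comes back to the route at 6.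

**Further compounds**

F1 | step 5 | 5-(1-hydroxytetradecylidene)-2,2-dimethyl-1,3-dioxane-4,6-dione | CCCCCCCCCCCCCC(O)=C1C(=O)OC(C)(C)OC1=O
F2 | step 5 | benzyl 3-oxohexadecanoate | CCCCCCCCCCCCCC(=O)CC(=O)OCc1ccccc1
F3 | step 4 | dibenzyl 2-{3-[4-(benzyloxy)phenyl]propyl}-2-tetradecanoylpropanedioate | CCCCCCCCCCCCCC(=O)C(CCCc1ccc(OCc2ccccc2)cc1)(C(=O)OCc1ccccc1)C(=O)OCc1ccccc1
F4 | step 4 | 2-[3-(4-hydroxyphenyl)propyl]-2-tetradecanoylpropanedioic acid | CCCCCCCCCCCCCC(=O)C(CCCc1ccc(O)cc1)(C(=O)O)C(=O)O
F5 | step 3 | 3-[4-(benzyloxy)phenyl]propanal | O=CCCc1ccc(OCc2ccccc2)cc1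
F6 | step 3 | 5-{3-[4-(benzyloxy)phenyl]propyl}-2,2-dimethyl-1,3-dioxane-4,6-dione | CC1(C)OC(=O)C(CCCc2ccc(OCc3ccccc3)cc2)C(=O)O1
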